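Ring-closing metathesis is used to form C3=C4 of ring C as a cyclic silyl enol ether. Ring C holds the only stereocentre, C2, which lies β to the C4 ketone and is easily lost by retro-oxa-Michael opening. Metathesis between a vinyl group on C2 and the silyl enol ether of an acetyl group on C4a closes the O1–C2–C3–C4–C4a–C8a ring without acid or base and delivers the ketone in masked form. The precursor 15 is an (S)-1-phenylallyl aryl ether with an ortho 1-silyloxyvinyl group. Its oxygens carry MOM acetals, so no Lewis acid is needed once C2 exists, and C8 is left free for later iodination and Stille prenylation.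

Key step: step 10

Remark: MOM protection of the 4-hydroxypyranone is drawn on O4; the 2-alkoxy-4-pyranone regioisomer, if it forms, gives the same pyranone in step 14.
Remark: the (Sa,Sc,Sc) phosphoramidite is assumed to give the S ether by analogy with the usual facial preference for cinnamyl carbonates; the mirror-image ligand would be used if the opposite sense were found.
Remark: flavanone numbering is used throughout (O1, C2–C4, C4a, C5–C8, C8a; ring A aromatic, ring C heterocyclic).

Step 1
Reactants: 1 4-bromo-3,5-dimethoxyphenol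
Product: 2 4-bromo-3,5-dimethoxyphenyl 4-methylbenzenesulfonate
Conditions: TsCl, Et3N, DMAP (cat.), CH2Cl2, 0 °C to rt
Reagents that add atoms: 4-methylbenzenesulfonyl chloride, Cc1ccc(cc1)S(Cl)(=O)=O
Why: Sulfonylation of the only phenol gives an aryl tosylate, chosen as the mask for the future O1 because it is inert to the Pd coupling, SOCl2, AlCl3 and BBr3 used before its removal and so keeps this oxygen distinct from the two that flank the bromide.

Step 2
Reactants: 2 4-bromo-3,5-dimethoxyphenyl 4-methylbenzenesulfonate; 3 dibenzyl malonate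
Product: 4 dibenzyl 2-[2,6-dimethoxy-4-(tosyloxy)phenyl]malonate
Conditions: Pd(dba)2 (3 mol%), [HP(t-Bu)3]BF4 (6 mol%), K3PO4, toluene, 80 °C
Reagents that add atoms: none
Why: Hartwig-type Pd-catalysed α-arylation of a malonate, in which the bulky electron-rich phosphine lets zerovalent palladium insert into the doubly ortho-substituted C–Br bond (the para sulfonate activates it and is itself inert with this ligand) and reductive elimination from the aryl palladium malonate forms the C–C bond.

Step 3
Reactants: 4 dibenzyl 2-[2,6-dimethoxy-4-(tosyloxy)phenyl]malonate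
Product: 5 2-[2,6-dimethoxy-4-(tosyloxy)phenyl]propanedioic acid
Conditions: H2 (1 atm), Pd/C (10 wt% palladium on carbon), EtOAc, rt
Reagents that add atoms: none
Why: Hydrogenolysis of the two benzyl esters frees the arylmalonic acid under neutral conditions at room temperature, which avoids both decarboxylation and base-induced loss of the tosylate.

Step 4
Reactants: 5 2-[2,6-dimethoxy-4-(tosyloxy)phenyl]propanedioic acid; 6 3-pentanone
Product: 8 3-[2,6-dimethoxy-4-(tosyloxy)phenyl]-6-ethyl-4-hydroxy-5-methylpyran-2-one, via chlorocarbonyl ketene 7 (not isolated)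
Conditions: SOCl2, toluene, rt to 80 °C, evaporate; then 3-pentanone, toluene, 110 °C
Reagents that add atoms: thionyl chloride, ClS(Cl)=O (chlorine of 7)
Why: SOCl2 converts arylmalonic acids into aryl(chlorocarbonyl)ketenes, and this 1,3-bis-electrophile is known to annulate enolisable ketones (C-acylation of the enol by the ketene, then O-acylation by the acid chloride with loss of HCl) to 3-aryl-4-hydroxypyran-2-ones, 3-pentanone being symmetrical so that only one pyranone can form.

Step 5
Reactants: 8 3-[2,6-dimethoxy-4-(tosyloxy)phenyl]-6-ethyl-4-hydroxy-5-methylpyran-2-one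
Product: 10 3-[3-acetyl-2,6-dihydroxy-4-(tosyloxy)phenyl]-6-ethyl-4-hydroxy-5-methylpyran-2-one, via dimethoxy acetophenone 9 (not isolated)
Conditions: AcCl (1.3 equiv), AlCl3 (5 equiv), CH2Cl2, 0 °C to rt; then BBr3 (6 equiv), −78 °C to rt; MeOH then H2O quench
Reagents that add atoms: acetyl chloride, CC(Cl)=O
Why: Friedel–Crafts acetylation occurs at one of the two equivalent free positions of ring A, each ortho and para to a methoxy group, and BBr3 then cleaves both aryl methyl ethers (any pyranone O-acetate falls off on quench) while the tosylate survives, so the exchange of protecting groups is finished before any stereocentre exists.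

Step 6
Reactants: 10 3-[3-acetyl-2,6-dihydroxy-4-(tosyloxy)phenyl]-6-ethyl-4-hydroxy-5-methylpyran-2-one
Product: 11 3-[3-acetyl-2,6-bis(methoxymethoxy)-4-(tosyloxy)phenyl]-6-ethyl-4-(methoxymethoxy)-5-methylpyran-2-one
Conditions: MOMCl (6 equiv), i-Pr2NEt (8 equiv), Bu4NI (cat.), CH2Cl2, 0 to 40 °C
Reagents that add atoms: chloromethyl methyl ether, COCCl
Why: O-Alkylation of the three acidic hydroxyls by the chloromethyl ether (Williamson-type acetal formation, iodide catalysis helping the hydrogen-bonded hydroxyl next to the acetyl group) installs MOM acetals that can be removed at the end by dilute protic acid, without Lewis acid or base.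

Step 7
Reactants: 11 3-[3-acetyl-2,6-bis(methoxymethoxy)-4-(tosyloxy)phenyl]-6-ethyl-4-(methoxymethoxy)-5-methylpyran-2-one
Product: 12 3-[3-acetyl-4-hydroxy-2,6-bis(methoxymethoxy)phenyl]-6-ethyl-4-(methoxymethoxy)-5-methylpyran-2-one
Conditions: NaOMe (excess), MeOH/THF, 45 °C; NH4Cl work-up
Reagents that add atoms: none
Why: Sulfonyl transfer to methoxide (transesterification at sulfur) releases the acetyl-stabilised phenoxide, excess methoxide consumes the methyl tosylate formed, and the MOM acetals and the fully substituted, sterically shielded 4-alkoxypyranone should tolerate methoxide.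

Step 8
Reactants: 12 3-[3-acetyl-4-hydroxy-2,6-bis(methoxymethoxy)phenyl]-6-ethyl-4-(methoxymethoxy)-5-methylpyran-2-one; 13 methyl cinnamyl carbonate
Product: 14 3-{3-acetyl-2,6-bis(methoxymethoxy)-4-[(1S)-1-phenylprop-2-enyloxy]phenyl}-6-ethyl-4-(methoxymethoxy)-5-methylpyran-2-one
Conditions: [Ir(cod)Cl]2 (2 mol%), (Sa,Sc,Sc)-O,O′-(1,1′-binaphthyl-2,2′-diyl) N,N-bis(1-phenylethyl)phosphoramidite (4 mol%, pre-activated with n-PrNH2), K3PO4, THF, 40 °C
Reagents that add atoms: none
Why: Ir-catalysed asymmetric allylic etherification (Hartwig–Helmchen type), in which the cyclometalated iridium phosphoramidite complex ionises the carbonate to a π-cinnamyl complex and the phenoxide attacks its benzylic terminus on the face fixed by the ligand, creating the future C2 stereocentre as the branched S ether.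

Step 9
Reactants: 14 3-{3-acetyl-2,6-bis(methoxymethoxy)-4-[(1S)-1-phenylprop-2-enyloxy]phenyl}-6-ethyl-4-(methoxymethoxy)-5-methylpyran-2-one
Product: 15 3-{3-[1-(tert-butyldimethylsilyloxy)vinyl]-2,6-bis(methoxymethoxy)-4-[(1S)-1-phenylprop-2-enyloxy]phenyl}-6-ethyl-4-(methoxymethoxy)-5-methylpyran-2-one
Conditions: TBSOTf, Et3N, CH2Cl2, −78 to 0 °C
Reagents that add atoms: tert-butyldimethylsilyl trifluoromethanesulfonate, CC(C)(C)[Si](C)(C)OS(=O)(=O)C(F)(F)F
Why: Soft enolisation of the aryl methyl ketone by a silyl triflate and a tertiary amine gives the only possible silyl enol ether without strong base or free acid, so the allylic benzylic ether stereocentre is not touched.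

Step 10
Reactants: 15 3-{3-[1-(tert-butyldimethylsilyloxy)vinyl]-2,6-bis(methoxymethoxy)-4-[(1S)-1-phenylprop-2-enyloxy]phenyl}-6-ethyl-4-(methoxymethoxy)-5-methylpyran-2-one
Product: 16 (2S)-4-(tert-butyldimethylsilyloxy)-6-[6-ethyl-4-(methoxymethoxy)-5-methyl-2-oxopyran-3-yl]-5,7-bis(methoxymethoxy)-2-phenyl-2H-chromene
Conditions: second-generation Grubbs catalyst RuCl2(=CHPh)(H2IMes)(PCy3) (10 mol%), 1,4-benzoquinone (20 mol%), toluene (0.005 M), 70 °C
Reagents that add atoms: none
Why: The ruthenium benzylidene first exchanges with the monosubstituted vinyl group of the allyl ether, the resulting alkylidene on C3 adds across the 1,1-disubstituted enol ether C4=CH2 in an intramolecular 2+2 cycloaddition, and cycloreversion of the ruthenacyclobutane releases ethene and leaves the C3=C4 bond. The closest known reactions are the ring-closing metathesis of silyl enol ethers with terminal alkenes to cyclic silyl enol ethers and that of aryl allyl ethers bearing an ortho alkenyl group to 2H-chromenes. Ring C is closed as a six-membered ring by ring-closing metathesis, the new double bond being endocyclic and the two alkenes being tethered through C4a, C8a and O1. No stereocentre is formed, and C2, set in step 8, is a spectator because no acid or base is present and 1,4-benzoquinone suppresses ruthenium hydride migration of the allylic double bond. Ring closure has to beat cross-metathesis, which high dilution, the six-membered ring and the reluctance of enol ethers to homodimerise should secure, and no other reactive alkene competes because the prenyl group is added later and the pyranone double bonds are tetrasubstituted.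

Step 11
Reactants: 16 (2S)-4-(tert-butyldimethylsilyloxy)-6-[6-ethyl-4-(methoxymethoxy)-5-methyl-2-oxopyran-3-yl]-5,7-bis(methoxymethoxy)-2-phenyl-2H-chromene
Product: 17 (2S)-6-[6-ethyl-4-(methoxymethoxy)-5-methyl-2-oxopyran-3-yl]-5,7-bis(methoxymethoxy)-2-phenylchroman-4-one
Conditions: Bu4NF, AcOH (1:1), THF, 0 °C
Reagents that add atoms: none
Why: Buffered fluoride desilylation cleaves the Si–O bond of the silyl enol ether while acetic acid protonates C3 at once, so the C4 ketone appears without a free base that could open ring C by retro-oxa-Michael reaction.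

Step 12
Reactants: 17 (2S)-6-[6-ethyl-4-(methoxymethoxy)-5-methyl-2-oxopyran-3-yl]-5,7-bis(methoxymethoxy)-2-phenylchroman-4-one
Product: 18 (2S)-6-[6-ethyl-4-(methoxymethoxy)-5-methyl-2-oxopyran-3-yl]-8-iodo-5,7-bis(methoxymethoxy)-2-phenylchroman-4-one
Conditions: NIS (1.1 equiv), DMF, rt, dark
Reagents that add atoms: N-iodosuccinimide, O=C1CCC(=O)N1I
Why: Electrophilic aromatic iodination can only occur at C8, the single unsubstituted carbon of ring A, which is activated by O1 and by the 5- and 7-alkoxy groups, and neutral NIS should leave the ketone, the MOM acetals, the unactivated 2-phenyl ring and C2 alone.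

Step 13
Reactants: 18 (2S)-6-[6-ethyl-4-(methoxymethoxy)-5-methyl-2-oxopyran-3-yl]-8-iodo-5,7-bis(methoxymethoxy)-2-phenylchroman-4-one; 19 tributyl(3-methylbut-2-enyl)stannane
Product: 20 (2S)-6-[6-ethyl-4-(methoxymethoxy)-5-methyl-2-oxopyran-3-yl]-5,7-bis(methoxymethoxy)-8-(3-methylbut-2-enyl)-2-phenylchroman-4-one
Conditions: Pd(PPh3)4 (10 mol%), toluene, 100 °C
Reagents that add atoms: none
Why: Stille coupling, in which oxidative addition of the aryl iodide, transfer of the prenyl group from tin and reductive elimination at the primary allylic carbon give the linear prenyl arene under neutral conditions that do not enolise the flavanone.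

Step 14
Reactants: 20 (2S)-6-[6-ethyl-4-(methoxymethoxy)-5-methyl-2-oxopyran-3-yl]-5,7-bis(methoxymethoxy)-8-(3-methylbut-2-enyl)-2-phenylchroman-4-one
Product: 21 (2S)-6-(6-ethyl-4-hydroxy-5-methyl-2-oxopyran-3-yl)-5,7-dihydroxy-8-(3-methylbut-2-enyl)-2-phenylchroman-4-one
Conditions: 3 M HCl (aq), MeOH, 40 °C
Reagents that add atoms: none
Why: Acid-catalysed acetal exchange with methanol removes the three MOM groups as dimethoxymethane, flavanones being expected to keep their C2 configuration under protic acid at moderate temperature and the conditions being mild enough that cyclisation of the prenyl group onto the 7-hydroxyl should not compete.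

Compound list
1 | 4-bromo-3,5-dimethoxyphenol | COc1cc(O)cc(OC)c1Br | starting material
2 | 4-bromo-3,5-dimethoxyphenyl 4-methylbenzenesulfonate | COc1cc(OS(=O)(=O)c2ccc(C)cc2)cc(OC)c1Br | intermediate
3 | dibenzyl malonate | O=C(CC(=O)OCc1ccccc1)OCc1ccccc1 | starting material
4 | dibenzyl 2-[2,6-dimethoxy-4-(tosyloxy)phenyl]malonate | COc1cc(OS(=O)(=O)c2ccc(C)cc2)cc(OC)c1C(C(=O)OCc1ccccc1)C(=O)OCc1ccccc1 | intermediate
5 | 2-[2,6-dimethoxy-4-(tosyloxy)phenyl]propanedioic acid | COc1cc(OS(=O)(=O)c2ccc(C)cc2)cc(OC)c1C(C(=O)O)C(=O)O | intermediate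
6 | 3-pentanone | CCC(=O)CC | starting material
7 | 2-[2,6-dimethoxy-4-(tosyloxy)phenyl]-3-oxoprop-2-enoyl chloride (aryl chlorocarbonyl ketene) | COc1cc(OS(=O)(=O)c2ccc(C)cc2)cc(OC)c1C(=C=O)C(=O)Cl | intermediate (not isolated)
8 | 3-[2,6-dimethoxy-4-(tosyloxy)phenyl]-6-ethyl-4-hydroxy-5-methylpyran-2-one | CCc1oc(=O)c(-c2c(OC)cc(OS(=O)(=O)c3ccc(C)cc3)cc2OC)c(O)c1C | intermediate
9 | 3-[3-acetyl-2,6-dimethoxy-4-(tosyloxy)phenyl]-6-ethyl-4-hydroxy-5-methylpyran-2-one | CCc1oc(=O)c(-c2c(OC)cc(OS(=O)(=O)c3ccc(C)cc3)c(C(C)=O)c2OC)c(O)c1C | intermediate (not isolated)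
10 | 3-[3-acetyl-2,6-dihydroxy-4-(tosyloxy)phenyl]-6-ethyl-4-hydroxy-5-methylpyran-2-one | CCc1oc(=O)c(-c2c(O)cc(OS(=O)(=O)c3ccc(C)cc3)c(C(C)=O)c2O)c(O)c1C | intermediate
11 | 3-[3-acetyl-2,6-bis(methoxymethoxy)-4-(tosyloxy)phenyl]-6-ethyl-4-(methoxymethoxy)-5-methylpyran-2-one | CCc1oc(=O)c(-c2c(OCOC)cc(OS(=O)(=O)c3ccc(C)cc3)c(C(C)=O)c2OCOC)c(OCOC)c1C | intermediate
12 | 3-[3-acetyl-4-hydroxy-2,6-bis(methoxymethoxy)phenyl]-6-ethyl-4-(methoxymethoxy)-5-methylpyran-2-one | CCc1oc(=O)c(-c2c(OCOC)cc(O)c(C(C)=O)c2OCOC)c(OCOC)c1C | intermediate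
13 | methyl cinnamyl carbonate, (E)-methyl 3-phenylprop-2-enyl carbonate | COC(=O)OC/C=C/c1ccccc1 | starting material
14 | 3-{3-acetyl-2,6-bis(methoxymethoxy)-4-[(1S)-1-phenylprop-2-enyloxy]phenyl}-6-ethyl-4-(methoxymethoxy)-5-methylpyran-2-one | CCc1oc(=O)c(-c2c(OCOC)cc(O[C@@H](C=C)c3ccccc3)c(C(C)=O)c2OCOC)c(OCOC)c1C | intermediate
15 | 3-{3-[1-(tert-butyldimethylsilyloxy)vinyl]-2,6-bis(methoxymethoxy)-4-[(1S)-1-phenylprop-2-enyloxy]phenyl}-6-ethyl-4-(methoxymethoxy)-5-methylpyran-2-one | CCc1oc(=O)c(-c2c(OCOC)cc(O[C@@H](C=C)c3ccccc3)c(C(=C)O[Si](C)(C)C(C)(C)C)c2OCOC)c(OCOC)c1C | intermediate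
16 | (2S)-4-(tert-butyldimethylsilyloxy)-6-[6-ethyl-4-(methoxymethoxy)-5-methyl-2-oxopyran-3-yl]-5,7-bis(methoxymethoxy)-2-phenyl-2H-chromene | CCc1oc(=O)c(-c2c(OCOC)cc3c(c2OCOC)C(O[Si](C)(C)C(C)(C)C)=C[C@@H](c2ccccc2)O3)c(OCOC)c1C | intermediate
17 | (2S)-6-[6-ethyl-4-(methoxymethoxy)-5-methyl-2-oxopyran-3-yl]-5,7-bis(methoxymethoxy)-2-phenylchroman-4-one | CCc1oc(=O)c(-c2c(OCOC)cc3c(c2OCOC)C(=O)C[C@@H](c2ccccc2)O3)c(OCOC)c1C | intermediate
18 | (2S)-6-[6-ethyl-4-(methoxymethoxy)-5-methyl-2-oxopyran-3-yl]-8-iodo-5,7-bis(methoxymethoxy)-2-phenylchroman-4-one | CCc1oc(=O)c(-c2c(OCOC)c(I)c3c(c2OCOC)C(=O)C[C@@H](c2ccccc2)O3)c(OCOC)c1C | intermediate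
19 | tributyl(3-methylbut-2-enyl)stannane | CCCC[Sn](CCCC)(CCCC)CC=C(C)C | starting material
20 | (2S)-6-[6-ethyl-4-(methoxymethoxy)-5-methyl-2-oxopyran-3-yl]-5,7-bis(methoxymethoxy)-8-(3-methylbut-2-enyl)-2-phenylchroman-4-one | CCc1oc(=O)c(-c2c(OCOC)c(CC=C(C)C)c3c(c2OCOC)C(=O)C[C@@H](c2ccccc2)O3)c(OCOC)c1C | intermediate
21 | (2S)-6-(6-ethyl-4-hydroxy-5-methyl-2-oxopyran-3-yl)-5,7-dihydroxy-8-(3-methylbut-2-enyl)-2-phenylchroman-4-one | CCc1oc(=O)c(-c2c(O)c(CC=C(C)C)c3c(c2O)C(=O)C[C@@H](c2ccccc2)O3)c(O)c1C | target

Total step count: 14.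
Longest linear sequence: 14 steps (1 to 21); building blocks 3, 6, 13 and 19 are bought.

Steps most likely to fail

Step 10. The ring closure may stall, because the 1,1-disubstituted enol ether sits between two ortho substituents and the product builds up a peri interaction between the 4-silyloxy group and the 5-MOM ether. Ruthenium hydride species may also move the allylic double bond into conjugation, with loss of the C2 stereocentre. The fallback gives up the metathesis and sets C2 by conjugate addition. It sets out from phenol 12. Condensation with N,N-dimethylformamide dimethyl acetal (toluene, 90 °C) should give the enaminone 3-{3-[(2E)-3-(dimethylamino)prop-2-enoyl]-4-hydroxy-2,6-bis(methoxymethoxy)phenyl}-6-ethyl-4-(methoxymethoxy)-5-methylpyran-2-one F1. Brief treatment with dilute HCl in CH2Cl2 at 0 °C, or with silica gel, should cyclise it with loss of dimethylamine to the chromone 6-[6-ethyl-4-(methoxymethoxy)-5-methyl-2-oxopyran-3-yl]-5,7-bis(methoxymethoxy)chromen-4-one F2. Enantioselective conjugate addition of phenylboronic acid (Pd(OCOCF3)2, the enantiomer of the pyridine-oxazoline ligand t-BuPyOx that delivers 2S, NH4PF6, H2O, 1,2-dichloroethane, 60 °C) would then give flavanone 17, where the route is rejoined before step 12.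

Step 8. The chelated, weakly nucleophilic phenoxide may attack slowly or at the unsubstituted allyl terminus. The product ether, which carries a good phenoxide leaving group, may also re-ionise on iridium and lose enantiomeric purity. The fallback sets out from phenol 12 and uses no allyl-metal intermediate. Mitsunobu etherification with enantiopure (R)-1-phenylprop-2-en-1-ol (PPh3, diisopropyl azodicarboxylate, toluene, 0 °C) substitutes at the carbinol carbon with inversion and should give ether 14 directly, where the route is rejoined before step 9.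

Step 13. Transfer of the prenyl group from tin may occur with allylic transposition, which would place the 1,1-dimethylallyl group on C8. Oxidative addition at the doubly ortho-substituted iodide may also be slow enough for protodeiodination to compete. The fallback sets out from iodide 18. Stille coupling with allyltributylstannane (Pd(PPh3)4, toluene, 100 °C), for which transposition changes nothing, should give (2S)-8-allyl-6-[6-ethyl-4-(methoxymethoxy)-5-methyl-2-oxopyran-3-yl]-5,7-bis(methoxymethoxy)-2-phenylchroman-4-one F3. Cross-metathesis with excess 2-methylbut-2-ene (second-generation Grubbs catalyst, CH2Cl2, 40 °C) would then turn the allyl group into the prenyl group of 20 with loss of propene, and the route is rejoined before step 14.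

Further compounds
F1 | step 10 | 3-{3-[(2E)-3-(dimethylamino)prop-2-enoyl]-4-hydroxy-2,6-bis(methoxymethoxy)phenyl}-6-ethyl-4-(methoxymethoxy)-5-methylpyran-2-one | CCc1oc(=O)c(-c2c(OCOC)cc(O)c(C(=O)/C=C/N(C)C)c2OCOC)c(OCOC)c1C
F2 | step 10 | 6-[6-ethyl-4-(methoxymethoxy)-5-methyl-2-oxopyran-3-yl]-5,7-bis(methoxymethoxy)chromen-4-one | CCc1oc(=O)c(-c2c(OCOC)cc3occc(=O)c3c2OCOC)c(OCOC)c1C
F0 | step 8 | none | none
F3 | step 13 | (2S)-8-allyl-6-[6-ethyl-4-(methoxymethoxy)-5-methyl-2-oxopyran-3-yl]-5,7-bis(methoxymethoxy)-2-phenylchroman-4-one | CCc1oc(=O)c(-c2c(OCOC)c(CC=C)c3c(c2OCOC)C(=O)C[C@@H](c2ccccc2)O3)c(OCOC)c1C
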